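## Analysis of the target

The target is an achiral polyphenol built around one hexasubstituted benzene, ring A. Numbered from the methoxy carbon, C1 carries OMe, C2, C4 and C6 each carry a 4-hydroxybenzyl group, C3 carries the only hydroxyl of ring A, and C5 carries a 2-(3-hydroxyphenyl)ethyl chain. There is no stereocenter and no stereogenic axis, so the only question of arrangement is which of six contiguous ring positions carries which group. The sensitive groups are the five electron-rich oxygenated arenes (the free polyphenol is prone to air oxidation), the three doubly benzylic CH2 groups, and the four outer phenols, which must be masked through enolate and acetylide chemistry. The difficulty is ring A itself: it is fully substituted, so any stepwise substitution or coupling on a preformed arene has to take place between two ortho neighbours. In addition, O1 and O3 must end as one methyl ether and one free phenol although both sit between two benzyl groups. The strategy rests on reading ring A as a four-carbon plus two-carbon combination: C2–C3–C4–C5, with the C3 oxygen and the groups on C2, C4 and C5, is the C3–C6 diene of a 4-oxygenated 2-pyranone, and C1–C6, with OMe and the third benzyl group, is a methoxyalkyne. All six substituents are then placed in one ring-forming operation, and the two oxygens arrive on different partners and never need to be told apart on the arene.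

## Retrosynthetic reasoning

**18 back to 17 and 16.** The last operations only unmask oxygen. The four outer phenols of 18 are carried as benzyl ethers in 17 (four O–CH2Ph bonds cut), and the C3 hydroxyl of 17 is carried as the pivalate in 16 (one acyl C–O bond cut). Benzyl ethers survive strong base, heat and hydride and leave together in one neutral reduction that does not touch the diarylmethane C–C bonds. The ester on O3 is removed before that reduction, so the oxidation-prone free polyphenol appears only in the final step.

**16 back to 10 and 14 (through 15).** Ring A is cut at C1–C2 and C5–C6. This separates a four-carbon piece (C2–C5, carrying O3 as the pivalate, two benzyl groups and the arylethyl chain), which is the diene of pyranyl pivalate 10, from a two-carbon piece (C1 with OMe, C6 with a benzyl group), which is ynol ether 14. Cutting here and nowhere else puts each ring oxygen on a different fragment, so the methyl ether and the masked phenol are distinct from the start. The forward reaction must add the alkyne across C3 and C6 of the pyranone to give bicyclic lactone 15, which then aromatizes by cycloreversion with decarboxylation. The benzyl-bearing alkyne carbon must bond to pyranone C6 and the methoxy-bearing carbon to pyranone C3. The acyl group on O4 of 10 makes the diene more electron-poor and later serves as the protecting group of O3.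

**10 back to 9 and 8.** The pivalate O–acyl bond is cut to give hydroxypyranone 9, and the lactone C2–O1 bond of 9 is cut to give the open 3,5-diketo ester 8. The pyranone is thus a cyclized triketide whose three carbon substituents are already attached to the chain. The forward steps are a lactonization through the C5 enol oxygen and an O-acylation at the only free hydroxyl.

**8 back to 3 (as dianion 7) and 6.** The chain of 8 is cut at C4–C5. This gives the β-keto ester 3, used as its dianion 7 (nucleophilic at the γ-carbon), and the N-methoxy-N-methylamide 6 as the acyl donor carrying the arylethyl chain. The cut lies between the part that holds both 4-benzyloxybenzyl groups and the part that holds the 3-benzyloxyphenyl ring, so the two kinds of aryl group come from separate, simple building blocks. The forward reaction must acylate the γ-carbon once and stop; the stable tetrahedral adduct of 6 ensures this.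

**3 back to 2, and 2 back to 1.** The C2–C3 bond of 3 is cut to two molecules of ester 2. The α-carbon of a 3-arylpropanoate already carries the ArCH2 group, so a self-Claisen condensation places both benzyl groups where the pyranone needs them without a separate benzylation. Ester 2 is the benzyl ether of commercial phenol 1.

**6 back to 5 and 4.** The amide C–N bond is cut to benzyl ester 5, which comes from commercial acid 4 by benzylation of both the phenol and the carboxyl group in one operation.

**14 back to 13 and 12, and 13 back to 11.** The propargylic C–C bond of 14 is cut to methoxyacetylide 13 and benzylic chloride 12. The acetylide comes from commercial acetal 11 by two eliminations and a deprotonation in one flask. The third 4-benzyloxybenzyl group is thus bought, and the ynol ether is reached in one operation.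

## Alternatives that were turned down

**Alternative 1:** The three 4-hydroxyphenyl rings would be disconnected instead of ring A. The triketone A1, a ring A core carrying three 4-hydroxybenzoyl groups, would be traced to the tris-ynone A2 and three equivalents of the siloxy diene A3. In the forward key step each terminal ynone would undergo a Diels–Alder reaction with A3, and acid-induced loss of the methoxy group would aromatize each adduct, giving six new bonds and three new rings at once. In its favour, cycloadditions of such dienes with ynones are dependable and their regiochemistry is unambiguous (para-hydroxyaryl ketones), so its key step is more certain to work than the chosen one. Against it, the hexasubstituted ring A must already exist, now with three acyl groups between ortho neighbours, so the real problem is moved to the synthesis of A2 and not solved. Three hindered diaryl ketones must afterwards be reduced to CH2, and the methyl and benzyl ethers on the core must be differentiated early. The chosen strategy builds ring A itself with all six substituents and needs no redox correction at the benzylic carbons.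

**Alternative 2:** Ring A would be cut at C1–C2 and C4–C5 into the symmetrical ketone A5 (supplying C2, C3 and C4 with two benzyl groups) and the allenoate A6 (supplying C5, C6 and C1). Under a strong alkoxide base the enolate of A5 would add to the central allene carbon, the second enolate would attack the ester, and tautomerization would give the resorcinol A4. Mono-O-methylation of A4 would lead to 17. In its favour, this is the shortest way to the fully substituted ring, and because A4 is symmetrical either hydroxyl may be methylated; on step count it is stronger than the chosen route. Against it, the single methylation of two equivalent, doubly flanked hydroxyls is statistical and should give unreacted, mono- and dimethylated material that is hard to separate. In addition, A6 has acidic positions beside the allene and is likely to isomerize to a conjugated dienoate under the base before the hindered secondary enolate adds. The chosen strategy gives up some brevity but fixes the methyl ether and the free phenol by construction and exposes no base-labile allene.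

**Alternative 3:** The three CH2–aryl bonds at C2, C4 and C6 would be cut, leading from the penta-O-benzyl target A7 to the tris(benzylic carbonate) core A8 and three equivalents of the boronic acid A9. The forward key step is a threefold benzylic Suzuki coupling with a palladium–diphosphine catalyst. In its favour, the coupling type is well established for benzylic carbonates, and the endgame is a single global hydrogenolysis, one step shorter than the chosen endgame. Against it, A8 is itself a hexasubstituted benzene that must be assembled by several substitutions on a resorcinol derivative, with the methyl and benzyl ethers set apart early. Each of the three couplings occurs at a benzylic carbon between two ortho substituents, and the carbonates para or ortho to oxygen are prone to ionization. Incomplete threefold coupling would give mixtures. The chosen strategy avoids both the long preparation of the core and three crowded couplings by forming ring A from acyclic pieces.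

Key step: step 9

Remark on the chemistry: compounds 3 and 8 are carried as mixtures of stereoisomers and keto–enol tautomers, because their sp3 centers become sp2 in pyranone 9; the target has no stereocenter.

## Route

**Step 1**
Reactants: 1 methyl 3-(4-hydroxyphenyl)propanoate
Product: 2 methyl 3-(4-benzyloxyphenyl)propanoate
Conditions: BnBr, K2CO3, acetone, reflux
Reagents that add atoms: benzyl bromide, BrCc1ccccc1
Why: Williamson ether synthesis; the phenoxide is alkylated on oxygen and the methyl ester is inert to K2CO3 in acetone.

**Step 2**
Reactants: 2 methyl 3-(4-benzyloxyphenyl)propanoate (two molecules)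
Product: 3 methyl 2-(4-benzyloxybenzyl)-5-(4-benzyloxyphenyl)-3-oxopentanoate
Conditions: NaH, MeOH (cat.), THF, 65 °C; then cold aq. HCl
Reagents that add atoms: none
Why: Claisen self-condensation, driven by deprotonation of the β-keto ester product, which still has one α-hydrogen; the new C2 stereocenter is formed racemic and disappears later.

**Step 3**
Reactants: 4 3-(3-hydroxyphenyl)propanoic acid
Product: 5 benzyl 3-(3-benzyloxyphenyl)propanoate
Conditions: BnBr (2.2 equiv), K2CO3, DMF, 60 °C
Reagents that add atoms: benzyl bromide, BrCc1ccccc1
Why: Williamson ether synthesis and carboxylate alkylation in one operation; both the phenoxide and the carboxylate are benzylated.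

**Step 4**
Reactants: 5 benzyl 3-(3-benzyloxyphenyl)propanoate
Product: 6 3-(3-benzyloxyphenyl)-N-methoxy-N-methylpropanamide
Conditions: MeNH(OMe)·HCl, i-PrMgCl, THF, −20 to 0 °C
Reagents that add atoms: N,O-dimethylhydroxylamine hydrochloride, CNOC.Cl
Why: Direct ester-to-Weinreb-amide aminolysis by the chloromagnesium amide; the chelated tetrahedral adduct prevents addition of the Grignard reagent to the product.

**Step 5**
Reactants: 3 methyl 2-(4-benzyloxybenzyl)-5-(4-benzyloxyphenyl)-3-oxopentanoate; 6 3-(3-benzyloxyphenyl)-N-methoxy-N-methylpropanamide
Product: 8 methyl 2,4-bis(4-benzyloxybenzyl)-7-(3-benzyloxyphenyl)-3,5-dioxoheptanoate, via dilithio dianion 7 (not isolated)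
Conditions: LiN(i-Pr)2 (2.1 equiv), THF, −78 to 0 °C; then 6, −78 to 0 °C; aq. HCl
Reagents that add atoms: none
Why: γ-Acylation of a β-keto ester dianion (Huckin–Weiler dianion chemistry); the more basic γ-carbanion attacks the amide, and the stable chelated tetrahedral adduct keeps the acidic diketone from forming until work-up, so the dianion is not quenched. The sp3 centers at C2 and C4 are uncontrolled and are lost in step 6.

**Step 6**
Reactants: 8 methyl 2,4-bis(4-benzyloxybenzyl)-7-(3-benzyloxyphenyl)-3,5-dioxoheptanoate
Product: 9 3,5-bis(4-benzyloxybenzyl)-6-[2-(3-benzyloxyphenyl)ethyl]-4-hydroxy-2H-pyran-2-one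
Conditions: DBU, PhMe, 80 °C; then aq. HCl
Reagents that add atoms: none
Why: Base-mediated lactonization of a 3,5-diketo ester; the C5 enol oxygen attacks the ester carbonyl (6-exo-trig) with loss of methanol, and formation of the conjugated 4-hydroxy-2-pyranone drives the closure.

**Step 7**
Reactants: 9 3,5-bis(4-benzyloxybenzyl)-6-[2-(3-benzyloxyphenyl)ethyl]-4-hydroxy-2H-pyran-2-one
Product: 10 3,5-bis(4-benzyloxybenzyl)-6-[2-(3-benzyloxyphenyl)ethyl]-2-oxo-2H-pyran-4-yl pivalate
Conditions: t-BuCOCl, Et3N, DMAP (cat.), CH2Cl2, 0 °C to rt
Reagents that add atoms: pivaloyl chloride, CC(C)(C)C(Cl)=O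
Why: O-Acylation of the acidic 4-hydroxyl; C3 is substituted so C-acylation cannot occur, and DMAP allows acyl transfer to settle on the 4-acyloxy-2-pyranone form.

**Step 8**
Reactants: 11 chloroacetaldehyde dimethyl acetal; 12 4-benzyloxybenzyl chloride
Product: 14 1-benzyloxy-4-(3-methoxyprop-2-ynyl)benzene, via sodium methoxyacetylide 13 (not isolated)
Conditions: 11 (2 equiv), NaNH2 (3 equiv per 11), NH3 (l), −33 °C; then 12, THF, −33 °C to rt; H2O work-up, chromatography on Et3N-deactivated silica
Reagents that add atoms: none
Why: Two successive eliminations (HCl, then methanol) and deprotonation give the alkoxyacetylide, which is alkylated by SN2 at the activated benzylic chloride. Exactly three equivalents of amide per acetal leave no free base to isomerize the propargylic product.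

**Step 9**
Reactants: 10 3,5-bis(4-benzyloxybenzyl)-6-[2-(3-benzyloxyphenyl)ethyl]-2-oxo-2H-pyran-4-yl pivalate; 14 1-benzyloxy-4-(3-methoxyprop-2-ynyl)benzene
Product: 16 2,4,6-tris(4-benzyloxybenzyl)-3-[2-(3-benzyloxyphenyl)ethyl]-5-methoxyphenyl pivalate, via oxabicyclic lactone 15 (not isolated)
Conditions: 14 (3 equiv), i-Pr2NEt (cat.), PhMe, sealed tube, 160 °C
Reagents that add atoms: none
Why: The ynol ether adds as the 2π partner across C3 and C6 of the pyranone diene in an inverse-electron-demand [4+2] cycloaddition, giving the 2-oxabicyclo[2.2.2]octadienone 15, whose lactone bridge leaves as CO2 by retro-[4+2] to give the benzene. The closest known reaction type is the Diels–Alder/decarboxylation of 2-pyranones with ynamines and alkoxyalkynes; a fully substituted 4-acyloxy-2-pyranone is a more demanding case and is expected to need the high temperature. Ring A closes by an intermolecular [4+2] annulation, four carbons from the pyranone and two from the alkyne, and the gain of aromaticity with loss of a gas makes the sequence irreversible. No stereocenter remains: the two bridgehead carbons of 15 form as a racemate with their relative configuration fixed by the bicycle, and both become sp2 in 16. The selectivity needed is regiochemical: the nucleophilic β-carbon of the ynol ether (bearing the benzyl group) must bond to pyranone C6 and the methoxy-bearing carbon to C3. This is expected from the polarization of both partners: C6 is the electrophilic terminus of the dienyl lactone, and in an asynchronous transition state the positive charge that develops on the alkyne is stabilized by the methoxy oxygen while the negative charge runs into the lactone carbonyl through C3. The pivaloyloxy group makes the diene more electron-poor than an alkoxy group would and withstands the temperature. The methyl ynol ether has no β-hydrogen for fragmentation to a ketene, so an excess can be heated, with a trace of hindered amine to suppress acid-catalysed hydration.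

**Step 10**
Reactants: 16 2,4,6-tris(4-benzyloxybenzyl)-3-[2-(3-benzyloxyphenyl)ethyl]-5-methoxyphenyl pivalate
Product: 17 2,4,6-tris(4-benzyloxybenzyl)-3-[2-(3-benzyloxyphenyl)ethyl]-5-methoxyphenol
Conditions: LiAlH4, THF, 0 °C to rt; then H2O, aq. NaOH
Reagents that add atoms: none
Why: Reductive cleavage of an aryl ester by hydride; the small hydride reaches the carbonyl shielded by the tert-butyl group and the two ortho benzyl groups, where alkoxide methanolysis could be slow. Benzyl and methyl ethers are inert.

**Step 11**
Reactants: 17 2,4,6-tris(4-benzyloxybenzyl)-3-[2-(3-benzyloxyphenyl)ethyl]-5-methoxyphenol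
Product: 18 2,4,6-tris(4-hydroxybenzyl)-3-[2-(3-hydroxyphenyl)ethyl]-5-methoxyphenol
Conditions: H2 (1 atm), Pd/C, EtOAc–MeOH, rt
Reagents that add atoms: none
Why: Catalytic hydrogenolysis of four benzylic C–O bonds; the diarylmethane C–C bonds and the aryl methyl ether are not cleaved under these conditions, and the oxidation-prone polyphenol is formed last under a reducing atmosphere.

## Compound list

1 | methyl 3-(4-hydroxyphenyl)propanoate | COC(=O)CCc1ccc(O)cc1 | starting material
2 | methyl 3-(4-benzyloxyphenyl)propanoate | COC(=O)CCc1ccc(OCc2ccccc2)cc1 | intermediate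
3 | methyl 2-(4-benzyloxybenzyl)-5-(4-benzyloxyphenyl)-3-oxopentanoate (racemic) | COC(=O)C(Cc1ccc(OCc2ccccc2)cc1)C(=O)CCc1ccc(OCc2ccccc2)cc1 | intermediate
4 | 3-(3-hydroxyphenyl)propanoic acid | OC(=O)CCc1cccc(O)c1 | starting material
5 | benzyl 3-(3-benzyloxyphenyl)propanoate | O=C(CCc1cccc(OCc2ccccc2)c1)OCc1ccccc1 | intermediate
6 | 3-(3-benzyloxyphenyl)-N-methoxy-N-methylpropanamide | CON(C)C(=O)CCc1cccc(OCc2ccccc2)c1 | intermediate
7 | dilithium bis-enolate (dianion) of 3 | [Li+].[Li+].COC([O-])=C(Cc1ccc(OCc2ccccc2)cc1)C([O-])=CCc1ccc(OCc2ccccc2)cc1 | intermediate (not isolated)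
8 | methyl 2,4-bis(4-benzyloxybenzyl)-7-(3-benzyloxyphenyl)-3,5-dioxoheptanoate (mixture of stereoisomers and tautomers) | COC(=O)C(Cc1ccc(OCc2ccccc2)cc1)C(=O)C(Cc1ccc(OCc2ccccc2)cc1)C(=O)CCc1cccc(OCc2ccccc2)c1 | intermediate
9 | 3,5-bis(4-benzyloxybenzyl)-6-[2-(3-benzyloxyphenyl)ethyl]-4-hydroxy-2H-pyran-2-one | O=c1oc(CCc2cccc(OCc3ccccc3)c2)c(Cc2ccc(OCc3ccccc3)cc2)c(O)c1Cc1ccc(OCc2ccccc2)cc1 | intermediate
10 | 3,5-bis(4-benzyloxybenzyl)-6-[2-(3-benzyloxyphenyl)ethyl]-2-oxo-2H-pyran-4-yl pivalate | O=c1oc(CCc2cccc(OCc3ccccc3)c2)c(Cc2ccc(OCc3ccccc3)cc2)c(OC(=O)C(C)(C)C)c1Cc1ccc(OCc2ccccc2)cc1 | intermediate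
11 | chloroacetaldehyde dimethyl acetal (2-chloro-1,1-dimethoxyethane) | COC(CCl)OC | starting material
12 | 4-benzyloxybenzyl chloride | ClCc1ccc(OCc2ccccc2)cc1 | starting material
13 | sodium methoxyacetylide | [Na+].[C-]#COC | intermediate (not isolated)
14 | 1-benzyloxy-4-(3-methoxyprop-2-ynyl)benzene | COC#CCc1ccc(OCc2ccccc2)cc1 | intermediate
15 | 4,6,7-tris(4-benzyloxybenzyl)-1-[2-(3-benzyloxyphenyl)ethyl]-8-methoxy-3-oxo-2-oxabicyclo[2.2.2]octa-5,7-dien-5-yl pivalate (racemic; bridgehead relation fixed by the bicycle) | O=C1OC2(CCc3cccc(OCc4ccccc4)c3)C(Cc3ccc(OCc4ccccc4)cc3)=C(OC(=O)C(C)(C)C)C1(Cc5ccc(OCc6ccccc6)cc5)C(OC)=C2Cc7ccc(OCc8ccccc8)cc7 | intermediate (not isolated)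
16 | 2,4,6-tris(4-benzyloxybenzyl)-3-[2-(3-benzyloxyphenyl)ethyl]-5-methoxyphenyl pivalate | COc1c(Cc2ccc(OCc3ccccc3)cc2)c(OC(=O)C(C)(C)C)c(Cc2ccc(OCc3ccccc3)cc2)c(CCc2cccc(OCc3ccccc3)c2)c1Cc1ccc(OCc2ccccc2)cc1 | intermediate
17 | 2,4,6-tris(4-benzyloxybenzyl)-3-[2-(3-benzyloxyphenyl)ethyl]-5-methoxyphenol | COc1c(Cc2ccc(OCc3ccccc3)cc2)c(O)c(Cc2ccc(OCc3ccccc3)cc2)c(CCc2cccc(OCc3ccccc3)c2)c1Cc1ccc(OCc2ccccc2)cc1 | intermediate
18 | 2,4,6-tris(4-hydroxybenzyl)-3-[2-(3-hydroxyphenyl)ethyl]-5-methoxyphenol | COc1c(Cc2ccc(O)cc2)c(O)c(Cc2ccc(O)cc2)c(CCc2cccc(O)c2)c1Cc1ccc(O)cc1 | target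

## Step count and least certain steps

Total: 11 steps. Longest linear sequence: 8 steps (steps 1, 2, 5, 6, 7, 9, 10, 11). Steps 3 and 4 and step 8 are side branches.

**Step 9 (key step).** The most likely failure is that cycloaddition at the fully substituted, only moderately electron-poor diene is slower than thermal oligomerization or hydration of the ynol ether, so the alkyne is consumed before it adds. A second risk is loss of regiocontrol, since both diene termini carry similar alkyl groups. The fallback makes the diene far more electron-poor. It sets out from hydroxypyranone 9, which with Tf2O and Et3N in CH2Cl2 at −78 °C should give 3,5-bis(4-benzyloxybenzyl)-6-[2-(3-benzyloxyphenyl)ethyl]-2-oxo-2H-pyran-4-yl trifluoromethanesulfonate F1. Its cycloaddition with 14 should proceed at lower temperature through the bicyclic lactone triflate F2 to 2,4,6-tris(4-benzyloxybenzyl)-3-[2-(3-benzyloxyphenyl)ethyl]-5-methoxyphenyl trifluoromethanesulfonate F3. Cleavage of the S–O bond with Et4NOH in dioxane would then give phenol 17, where the route is rejoined.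

**Step 8.** The risks are base-induced propargyl-to-allenyl isomerization of the product, competing attack of methoxide or ammonia on the reactive benzylic chloride, and hydration of the ynol ether during work-up. The fallback replaces the SN2 alkylation by a cross-coupling. It sets out from 13 (made as in step 8, ammonia replaced by THF), which with ZnCl2 would give chloro(methoxyethynyl)zinc F4. Negishi coupling of this much less basic alkynylzinc with chloride 12 under Pd(PPh3)4 catalysis in THF would give 14.

**Step 5.** The risks are incomplete formation of the dianion, slow acylation at the hindered secondary γ-carbanion, and proton transfer that returns starting β-keto ester. The fallback forms the same C–C bond by aldol addition and adjusts the oxidation level afterwards. It sets out from 6, which is reduced (LiAlH4, THF, −78 °C) to 3-(3-benzyloxyphenyl)propanal F5. Addition of dianion 7 to this aldehyde would give methyl 2,4-bis(4-benzyloxybenzyl)-7-(3-benzyloxyphenyl)-5-hydroxy-3-oxoheptanoate F6, and oxidation with Dess–Martin periodinane would return to diketo ester 8.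

**Step 2.** The risks are incomplete condensation and reversal by retro-Claisen cleavage or ester hydrolysis during work-up. The fallback is a directed crossed Claisen condensation. It sets out from 2, which is saponified (LiOH, THF–H2O) to 3-(4-benzyloxyphenyl)propanoic acid F7 and converted with oxalyl chloride into 3-(4-benzyloxyphenyl)propanoyl chloride F8. Acylation of the lithium enolate of 2 (two equivalents, LiN(i-Pr)2, THF, −78 °C) with this chloride would give 3.

## Further compounds

F1 | step 9 | 3,5-bis(4-benzyloxybenzyl)-6-[2-(3-benzyloxyphenyl)ethyl]-2-oxo-2H-pyran-4-yl trifluoromethanesulfonate | O=c1oc(CCc2cccc(OCc3ccccc3)c2)c(Cc2ccc(OCc3ccccc3)cc2)c(OS(=O)(=O)C(F)(F)F)c1Cc1ccc(OCc2ccccc2)cc1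
F2 | step 9 | 4,6,7-tris(4-benzyloxybenzyl)-1-[2-(3-benzyloxyphenyl)ethyl]-8-methoxy-3-oxo-2-oxabicyclo[2.2.2]octa-5,7-dien-5-yl trifluoromethanesulfonate (racemic, not isolated) | O=C1OC2(CCc3cccc(OCc4ccccc4)c3)C(Cc3ccc(OCc4ccccc4)cc3)=C(OS(=O)(=O)C(F)(F)F)C1(Cc5ccc(OCc6ccccc6)cc5)C(OC)=C2Cc7ccc(OCc8ccccc8)cc7
F3 | step 9 | 2,4,6-tris(4-benzyloxybenzyl)-3-[2-(3-benzyloxyphenyl)ethyl]-5-methoxyphenyl trifluoromethanesulfonate | COc1c(Cc2ccc(OCc3ccccc3)cc2)c(OS(=O)(=O)C(F)(F)F)c(Cc2ccc(OCc3ccccc3)cc2)c(CCc2cccc(OCc3ccccc3)c2)c1Cc1ccc(OCc2ccccc2)cc1
F4 | step 8 | chloro(methoxyethynyl)zinc | COC#C[Zn]Cl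
F5 | step 5 | 3-(3-benzyloxyphenyl)propanal | O=CCCc1cccc(OCc2ccccc2)c1
F6 | step 5 | methyl 2,4-bis(4-benzyloxybenzyl)-7-(3-benzyloxyphenyl)-5-hydroxy-3-oxoheptanoate (mixture of diastereomers) | COC(=O)C(Cc1ccc(OCc2ccccc2)cc1)C(=O)C(Cc1ccc(OCc2ccccc2)cc1)C(O)CCc1cccc(OCc2ccccc2)c1
F7 | step 2 | 3-(4-benzyloxyphenyl)propanoic acid | OC(=O)CCc1ccc(OCc2ccccc2)cc1
F8 | step 2 | 3-(4-benzyloxyphenyl)propanoyl chloride | ClC(=O)CCc1ccc(OCc2ccccc2)cc1
A1 | alternative 1 | {2-benzyloxy-4-[2-(3-benzyloxyphenyl)ethyl]-6-methoxybenzene-1,3,5-triyl}tris[(4-hydroxyphenyl)methanone] | COc1c(C(=O)c2ccc(O)cc2)c(OCc2ccccc2)c(C(=O)c2ccc(O)cc2)c(CCc2cccc(OCc3ccccc3)c2)c1C(=O)c1ccc(O)cc1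
A2 | alternative 1 | 1,1',1''-{2-benzyloxy-4-[2-(3-benzyloxyphenyl)ethyl]-6-methoxybenzene-1,3,5-triyl}tris(prop-2-yn-1-one) | COc1c(C(=O)C#C)c(OCc2ccccc2)c(C(=O)C#C)c(CCc2cccc(OCc3ccccc3)c2)c1C(=O)C#C
A3 | alternative 1 | trans-1-methoxy-3-(trimethylsilyloxy)buta-1,3-diene | CO/C=C/C(=C)O[Si](C)(C)C
A4 | alternative 2 | 2,4,6-tris(4-benzyloxybenzyl)-5-[2-(3-benzyloxyphenyl)ethyl]benzene-1,3-diol | Oc1c(Cc2ccc(OCc3ccccc3)cc2)c(O)c(Cc2ccc(OCc3ccccc3)cc2)c(CCc2cccc(OCc3ccccc3)c2)c1Cc1ccc(OCc2ccccc2)cc1
A5 | alternative 2 | 1,5-bis(4-benzyloxyphenyl)pentan-3-one | O=C(CCc1ccc(OCc2ccccc2)cc1)CCc1ccc(OCc2ccccc2)cc1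
A6 | alternative 2 | ethyl 2-(4-benzyloxybenzyl)-5-(3-benzyloxyphenyl)penta-2,3-dienoate (racemic) | CCOC(=O)C(Cc1ccc(OCc2ccccc2)cc1)=C=CCc1cccc(OCc2ccccc2)c1
A7 | alternative 3 | 2-benzyloxy-1,3,5-tris(4-benzyloxybenzyl)-4-[2-(3-benzyloxyphenyl)ethyl]-6-methoxybenzene | COc1c(Cc2ccc(OCc3ccccc3)cc2)c(OCc2ccccc2)c(Cc2ccc(OCc3ccccc3)cc2)c(CCc2cccc(OCc3ccccc3)c2)c1Cc1ccc(OCc2ccccc2)cc1
A8 | alternative 3 | {2-benzyloxy-4-[2-(3-benzyloxyphenyl)ethyl]-6-methoxybenzene-1,3,5-triyl}tris(methylene) trimethyl tricarbonate | COc1c(COC(=O)OC)c(OCc2ccccc2)c(COC(=O)OC)c(CCc2cccc(OCc3ccccc3)c2)c1COC(=O)OC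
A9 | alternative 3 | (4-benzyloxyphenyl)boronic acid | OB(O)c1ccc(OCc2ccccc2)cc1
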